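## Retrosynthetic overview

1. Target 13 ⇒ racemic epoxy diol 11 + veratroyl chloride 12. The C6–O ester bond is made last by an enantiomer-selective acyl transfer, which also fixes the absolute configuration.
2. 11 ⇒ (±)-jaeschkeanadiol 10. The oxirane (C8–O, C9–O) is closed by 6α-OH-directed epoxidation.
3. 10 ⇒ bicyclic hydroxy ketone 9 + isopropyl–cerium (C4–iPr bond).
4. 9 ⇒ diene 8 by ring-closing metathesis (C8=C9). 8 ⇒ enol silane 2 + aldehyde 4 by anti-aldol (C5–C6). 2 ⇒ 3-methylcyclopent-2-enone + allylcopper (C1–C10).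
5. Ring order: cyclopentane (bought) → cycloheptene (metathesis) → oxirane.

Numbering note: positions use daucane numbering. C1 is the ring-fusion carbon bearing CH3; C2, C3 are the cyclopentane CH2 groups; C4 is the carbinol carbon bearing isopropyl; C5 is the ring-fusion CH; C6 is the ester carbon; C7 is CH2; C8 is the methyl-bearing alkene/epoxide carbon; C9 is the alkene/epoxide CH; C10 is CH2.

Assumption: compounds 2 and 5–11 are racemic and each SMILES shows the enantiomer that ends up in 13; the diamine antipode used in step 7 (both come from proline) is the one that a single screening run shows to acylate (6S)-11.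

## Route

Step 1
Reactants: 1 3-methylcyclopent-2-en-1-one
Product: 2 trimethyl{[(3R)-3-methyl-3-(prop-2-en-1-yl)cyclopent-1-en-1-yl]oxy}silane (racemic)
Conditions: allylMgCl, CuBr·SMe2, LiCl, TMSCl, THF, −78 °C; Et3N/pentane work-up, used crude
Reagents that add atoms: allylmagnesium chloride, C=CC[Mg]Cl; chlorotrimethylsilane, C[Si](C)(C)Cl
Why: TMSCl-accelerated conjugate (1,4-) addition of an allylcopper reagent to a β,β-disubstituted enone, in which silyl trapping suppresses 1,2-addition, creates the C1 quaternary carbon (racemic) and stores the enolate regiospecifically on the quaternary side as the silyl enol ether.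

Step 2
Reactants: 3 3-methylbut-3-en-1-ol
Product: 4 3-methylbut-3-enal
Conditions: Dess–Martin periodinane, pyridine, CH2Cl2, 0 °C; cold filtration, solution used at once
Reagents that add atoms: none
Why: Dess–Martin oxidation of a primary alcohol under pyridine buffering stops at the aldehyde and avoids acid- or base-induced migration of the double bond into conjugation.

Step 3
Reactants: 2 silyl enol ether; 4 3-methylbut-3-enal
Product: 8 (2S,3R)-2-[(1S)-1-hydroxy-3-methylbut-3-en-1-yl]-3-methyl-3-(prop-2-en-1-yl)cyclopentan-1-one (racemic), via lithium enolate 5 (not isolated), via dicyclohexylboron enolate 6 (not isolated), via boron aldolate 7 (not isolated)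
Conditions: MeLi, THF, 0 °C; Chx2BCl, −78 °C; 4 (1.5 equiv), −78 → −20 °C; pH 7 buffer, MeOH, 30% H2O2, 0 °C
Reagents that add atoms: none
Why: Stork regeneration of the regiodefined enolate with MeLi, lithium-to-boron exchange and a boron aldol reaction through a Zimmerman–Traxler chair, in which the ring-locked E(O)-enolate with the aldehyde chain equatorial gives the anti C5/C6 relationship, the aldehyde enters on the enolate face opposite the larger allyl group (side chain cis to CH3, as needed for trans ring fusion), and the non-basic boron enolate does not deprotonate the enolisable aldehyde.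

Step 4
Reactants: 8 aldol diene
Product: 9 (3aR,8S,8aS)-8-hydroxy-3a,6-dimethyl-3,3a,4,7,8,8a-hexahydroazulen-1(2H)-one (racemic)
Conditions: second-generation Hoveyda–Grubbs catalyst RuCl2(H2IMes)(=CH–C6H4-2-OiPr) (5 mol%), 1,4-benzoquinone (10 mol%), CH2Cl2 (5 mM), 40 °C
Reagents that add atoms: none
Why: Ring-closing metathesis between the allyl group and the 1,1-disubstituted methallyl alkene closes the seven-membered ring as the trisubstituted C8=C9 cycloheptene with loss of ethene, tolerates the free alcohol and ketone, changes no stereocentre and turns the trans-disposed chains into the trans-fused hydroazulene.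

Step 5
Reactants: 9 bicyclic hydroxy ketone
Product: 10 (3R,3aS,4S,8aR)-6,8a-dimethyl-3-(propan-2-yl)-1,2,3,3a,4,5,8,8a-octahydroazulene-3,4-diol (racemic jaeschkeanadiol)
Conditions: iPrLi (3.5 equiv), CeCl3 (3.5 equiv), THF, −78 °C; aq NH4Cl
Reagents that add atoms: isopropyllithium, CC(C)[Li]
Why: Imamoto organocerium 1,2-addition (low basicity suppresses enolisation, retro-aldol and β-hydride reduction) attacks C4 from the α face, away from the axial β-methyl on C1 and past the small axial H5, so the tertiary hydroxyl ends up β and isopropyl α.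

Step 6
Reactants: 10 racemic jaeschkeanadiol
Product: 11 (1R,4R,5S,6S,8R,9S)-8,9-epoxydaucane-4,6-diol (racemic 8α,9α-epoxyjaeschkeanadiol)
Conditions: VO(acac)2 (5 mol%), tBuOOH (1.3 equiv), 2,6-lutidine (0.2 equiv), CH2Cl2, 0 °C
Reagents that add atoms: tert-butyl hydroperoxide, CC(C)(C)OO
Why: Homoallylic-hydroxyl-directed vanadium-catalysed epoxidation, in which the 6α-alkoxide bound to pentavalent vanadium delivers the peroxide oxygen to the α face of C8=C9 (also the face free of the β angular methyl), sets C8 and C9, while the lutidine buffer prevents acid-promoted transannular opening by the 4β-OH.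

Step 7
Reactants: 11 racemic epoxy diol; 12 3,4-dimethoxybenzoyl chloride
Product: 13 (1R,4R,5S,6S,8R,9S)-8,9-epoxy-4-hydroxydaucan-6-yl 3,4-dimethoxybenzoate
Conditions: (S)-1-methyl-2-[(1,3-dihydro-2H-isoindol-2-yl)methyl]pyrrolidine (3 mol%), 12 (0.48 equiv), Et3N (0.5 equiv), 4 Å MS, EtCN, −78 °C, stopped at about 45% conversion; chromatography, one recrystallisation
Reagents that add atoms: none
Why: Proposed new method: a catalytic enantiomer-selective veratroyl transfer (kinetic resolution of racemic 11) makes the C6–O ester bond and fixes the absolute configuration of all six stereocentres at once, because the proline-derived diamine and 12 form a rigid chiral N-acylammonium chloride that should acylate only the C6–OH of the (6S)-enantiomer, whose rigid trans-hydroazulene presents a small C7H2 flank and a fully substituted C5 flank, while the tertiary C4–OH stays inert and Et3N turns the catalyst over; the closest known reaction type is the chiral 1,2-diamine-catalysed benzoylative kinetic resolution of 2-substituted cycloalkanols with benzoyl chloride, not yet shown for a 3,4-dimethoxybenzoyl donor, a cycloheptanol or a substrate carrying a free tertiary hydroxyl and an epoxide.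

## Compound list

1 | 3-methylcyclopent-2-en-1-one | CC1=CC(=O)CC1 | starting material
2 | trimethyl{[(3R)-3-methyl-3-(prop-2-en-1-yl)cyclopent-1-en-1-yl]oxy}silane (racemic) | C=CC[C@@]1(C)CCC(O[Si](C)(C)C)=C1 | intermediate
3 | 3-methylbut-3-en-1-ol (isoprenol) | CC(=C)CCO | starting material
4 | 3-methylbut-3-enal | CC(=C)CC=O | intermediate
5 | lithium (3R)-3-methyl-3-(prop-2-en-1-yl)cyclopent-1-en-1-olate (racemic) | C=CC[C@@]1(C)CCC(O[Li])=C1 | intermediate
6 | dicyclohexyl{[(3R)-3-methyl-3-(prop-2-en-1-yl)cyclopent-1-en-1-yl]oxy}borane (racemic) | C=CC[C@@]1(C)CCC(OB(C2CCCCC2)C2CCCCC2)=C1 | intermediate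
7 | O-dicyclohexylboryl aldolate of 8 (racemic) | C=CC[C@@]1(C)CCC(=O)[C@@H]1[C@@H](OB(C2CCCCC2)C2CCCCC2)CC(C)=C | intermediate
8 | (2S,3R)-2-[(1S)-1-hydroxy-3-methylbut-3-en-1-yl]-3-methyl-3-(prop-2-en-1-yl)cyclopentan-1-one (racemic; anti aldol, side chain cis to CH3) | C=CC[C@@]1(C)CCC(=O)[C@@H]1[C@@H](O)CC(C)=C | intermediate
9 | (3aR,8S,8aS)-8-hydroxy-3a,6-dimethyl-3,3a,4,7,8,8a-hexahydroazulen-1(2H)-one (racemic; trans-fused) | O[C@H]2CC(C)=CC[C@@]3(C)CCC(=O)[C@H]23 | intermediate
10 | (3R,3aS,4S,8aR)-6,8a-dimethyl-3-(propan-2-yl)-1,2,3,3a,4,5,8,8a-octahydroazulene-3,4-diol (racemic jaeschkeanadiol; 4β-OH, 6α-OH) | O[C@H]2CC(C)=CC[C@@]3(C)CC[C@@](O)(C(C)C)[C@H]23 | intermediate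
11 | (1R,4R,5S,6S,8R,9S)-8,9-epoxydaucane-4,6-diol (racemic; 8α,9α-epoxide, 4β-OH, 6α-OH) | O[C@H]2C[C@@]3(C)O[C@H]3C[C@@]3(C)CC[C@@](O)(C(C)C)[C@H]23 | intermediate
12 | 3,4-dimethoxybenzoyl chloride (veratroyl chloride) | COc1ccc(C(=O)Cl)cc1OC | starting material
13 | (1R,4R,5S,6S,8R,9S)-8,9-epoxy-4-hydroxydaucan-6-yl 3,4-dimethoxybenzoate (8α,9α-epoxyjaeschkeanadiol 6-veratrate) | COc1ccc(C(=O)O[C@H]2C[C@@]3(C)O[C@H]3C[C@@]3(C)CC[C@@](O)(C(C)C)[C@H]23)cc1OC | target

## Step count and risks

Total step count: 7. Longest linear sequence: 6 (steps 1, 3, 4, 5, 6, 7).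

The three steps most likely to fail:

**Step 3 (aldol).** The enolate faces differ only by CH3 versus allyl, so the facial ratio is expected to be modest. The anti/syn ratio of a hindered cyclopentanone enolate is not guaranteed, and the aldehyde is labile. Cis-chain isomers are removed after step 4. If too much C6 epimer forms, C6 is no longer set by the aldol. The fallback sets out from 8 as its mixture with the syn aldol (2S,3R,1'R)-2-(1-hydroxy-3-methylbut-3-en-1-yl)-3-methyl-3-(prop-2-en-1-yl)cyclopentan-1-one F1. The mixture is taken through the conditions of steps 4 and 5, giving 9 with the 8-epi hydroxy ketone F2 and then 10 with 6-epi-jaeschkeanadiol F3. Dess–Martin oxidation of the 10/F3 mixture converges on one compound, 4β-hydroxydauc-8-en-6-one F4. Me4NBH(OAc)3 in MeCN/AcOH at −40 °C then delivers hydride from the tertiary 4β-hydroxyl to the β face of C6 (anti-1,3 reduction), and the route is rejoined at 10.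

**Step 5 (isopropyl addition).** The cerium aldolate could enolise or undergo retro-aldol cleavage, and β-hydride reduction could compete. The fallback sets out from 9: TESCl/imidazole gives the triethylsilyl ether F5, iPrLi/CeCl3 gives the silylated tertiary alcohol F6, and Bu4NF removes the silyl group, rejoining at 10.

**Step 7 (new enantiomer-selective veratroylation).** The selectivity factor may be too low; a factor of about 40 or more is needed for roughly 93–95% ee at 45% conversion before recrystallisation. The known-chemistry fallback sets out from racemic 10. Esterification with (S)-2-methoxy-2-phenylacetic acid (DCC, DMAP) gives the O-methylmandelate of the (1R,4R,5S,6S)-diol F7 and the diastereomeric O-methylmandelate of its antipode F8, which are separated by chromatography or crystallisation. K2CO3/MeOH cleaves F7 and the route comes back at 10 as a single enantiomer. This is epoxidised as in step 6 to enantiopure 11 and acylated with 12, Et3N and DMAP (no chiral catalyst) to give 13.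

## Further compounds

F1 | step 3 | (2S,3R)-2-[(1R)-1-hydroxy-3-methylbut-3-en-1-yl]-3-methyl-3-(prop-2-en-1-yl)cyclopentan-1-one (syn aldol, C6 epimer of 8) | C=CC[C@@]1(C)CCC(=O)[C@@H]1[C@H](O)CC(C)=C
F2 | step 3 | (3aR,8R,8aS)-8-hydroxy-3a,6-dimethyl-3,3a,4,7,8,8a-hexahydroazulen-1(2H)-one (8-epimer of 9) | O[C@@H]2CC(C)=CC[C@@]3(C)CCC(=O)[C@H]23
F3 | step 3 | (3R,3aS,4R,8aR)-6,8a-dimethyl-3-(propan-2-yl)-1,2,3,3a,4,5,8,8a-octahydroazulene-3,4-diol (6-epi-jaeschkeanadiol) | O[C@@H]2CC(C)=CC[C@@]3(C)CC[C@@](O)(C(C)C)[C@H]23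
F4 | step 3 | (1R,4R,5R)-4-hydroxydauc-8-en-6-one (4β-OH, 5α-H) | O=C2CC(C)=CC[C@@]3(C)CC[C@@](O)(C(C)C)[C@H]23
F5 | step 5 | triethylsilyl ether of 9 (6α-OSiEt3) | CC[Si](CC)(CC)O[C@H]2CC(C)=CC[C@@]3(C)CCC(=O)[C@H]23
F6 | step 5 | 6-O-triethylsilyl ether of 10 | CC[Si](CC)(CC)O[C@H]2CC(C)=CC[C@@]3(C)CC[C@@](O)(C(C)C)[C@H]23
F7 | step 7 | 6-O-[(S)-2-methoxy-2-phenylacetyl] ester of (1R,4R,5S,6S)-10 | CO[C@@H](c1ccccc1)C(=O)O[C@H]2CC(C)=CC[C@@]3(C)CC[C@@](O)(C(C)C)[C@H]23
F8 | step 7 | 6-O-[(S)-2-methoxy-2-phenylacetyl] ester of (1S,4S,5R,6R)-10 (antipodal diol) | CO[C@@H](c1ccccc1)C(=O)O[C@@H]2CC(C)=CC[C@]3(C)CC[C@](O)(C(C)C)[C@@H]23
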